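**Plan**
1. Numbering: naphthalene C1 carries the 4-hydroxyphenyl ring, C2 and C3 the two 2,4-dihydroxybenzoyl groups, C4 is CH, and ring A (C4a–C8a) is the catechol ring. Ring B is cut at C2–C3 and C1–C8a, which gives two 1,3-diarylpropynones: C2 and C3 are their carbonyl-bound alkyne carbons, C1 is the aryl-bound alkyne carbon of one, and C8a is an ortho carbon of the aryl group of the other.
2. The ortho oxygens of the two aroyl rings are bridged by a propane-1,3-diyl chain so that the ring-forming event is intramolecular. The chain is built by two Williamson etherifications, each aldehyde then takes up its arylacetylide, and MnO2 gives the bis-ynone.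
3. Irradiation closes ring B and, with it, the 13-membered ring through the bridge. BBr3 then opens the bridge and frees the phenols.
4. Regiocontrol: the aryl group meant for C1 carries two tert-butyl groups beside its oxygen, so neither of its ortho carbons can serve as C8a. They are removed last by acid-mediated transfer to toluene.
5. The target has no stereocentre and no stable stereoaxis; the carbinol centres made on the way are oxidised to ketones.

Key step: step 8

Remark: carbinols 8, 9 and 12 are carried as racemates or diastereomer mixtures, since their stereocentres disappear in step 7.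

**Route**

Step 1
Reactants: 1 2-hydroxy-4-methoxybenzaldehyde; 2 1-bromo-3-chloropropane
Product: 3 2-(3-chloropropoxy)-4-methoxybenzaldehyde
Conditions: K2CO3, 2 (3 equiv), DMF, 50 °C
Reagents that add atoms: none
Why: Williamson ether synthesis in which the phenoxide displaces bromide much faster than chloride, and the excess dihalide suppresses double alkylation.

Step 2
Reactants: 4 3,5-di-tert-butyl-4-hydroxybenzaldehyde
Product: 5 3,5-di-tert-butyl-4-(methoxymethoxy)benzaldehyde
Conditions: NaH, DMF, 0 °C; then ClCH2OCH3, 0 °C to rt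
Reagents that add atoms: chloromethyl methyl ether, COCCl
Why: Methoxymethyl protection by O-alkylation of the sodium phenoxide with a highly reactive α-chloro ether should succeed even between two tert-butyl groups, and it masks a phenol that would otherwise quench the ketone triplet of step 8 by hydrogen transfer.

Step 3
Reactants: 5 3,5-di-tert-butyl-4-(methoxymethoxy)benzaldehyde
Product: 6 1,3-di-tert-butyl-5-ethynyl-2-(methoxymethoxy)benzene
Conditions: dimethyl (1-diazo-2-oxopropyl)phosphonate, K2CO3, MeOH, rt
Reagents that add atoms: dimethyl (1-diazo-2-oxopropyl)phosphonate, CC(=O)C(=[N+]=[N-])P(=O)(OC)OC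
Why: Seyferth–Gilbert homologation with the Ohira–Bestmann reagent converts a non-enolisable aryl aldehyde into the terminal alkyne under mildly basic conditions that leave the acetal untouched.

Step 4
Reactants: 6 1,3-di-tert-butyl-5-ethynyl-2-(methoxymethoxy)benzene; 3 2-(3-chloropropoxy)-4-methoxybenzaldehyde
Product: 8 1-[2-(3-chloropropoxy)-4-methoxyphenyl]-3-[3,5-di-tert-butyl-4-(methoxymethoxy)phenyl]prop-2-yn-1-ol (racemic), via lithium arylacetylide 7 (not isolated)
Conditions: n-BuLi, THF, −78 °C; then 3, −78 to −20 °C; aq. NH4Cl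
Reagents that add atoms: none
Why: 1,2-Addition of a lithium acetylide to an aryl aldehyde is fast at low temperature, where the primary alkyl chloride is inert to the acetylide in the absence of a polar additive.

Step 5
Reactants: 8 1-[2-(3-chloropropoxy)-4-methoxyphenyl]-3-[3,5-di-tert-butyl-4-(methoxymethoxy)phenyl]prop-2-yn-1-ol; 1 2-hydroxy-4-methoxybenzaldehyde
Product: 9 2-[3-(2-{3-[3,5-di-tert-butyl-4-(methoxymethoxy)phenyl]-1-hydroxyprop-2-yn-1-yl}-5-methoxyphenoxy)propoxy]-4-methoxybenzaldehyde (racemic)
Conditions: K2CO3, NaI (0.2 equiv), DMF, 60 °C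
Reagents that add atoms: none
Why: Williamson etherification in which K2CO3 ionises only the phenol of 1, iodide converts the chloride into the more reactive iodide in the flask (Finkelstein exchange), and the secondary propargylic alcohol is too weak an acid to be deprotonated.

Step 6
Reactants: 9 the aldehyde–carbinol of step 5; 10 4-ethynyl-1,2-dimethoxybenzene
Product: 12 3-[3,5-di-tert-butyl-4-(methoxymethoxy)phenyl]-1-[2-(3-{2-[3-(3,4-dimethoxyphenyl)-1-hydroxyprop-2-yn-1-yl]-5-methoxyphenoxy}propoxy)-4-methoxyphenyl]prop-2-yn-1-ol (diastereomer mixture), via lithium (3,4-dimethoxyphenyl)acetylide 11 (not isolated)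
Conditions: 10 (2.3 equiv), n-BuLi (2.2 equiv), THF, −78 °C; then 9, −78 to 0 °C; aq. NH4Cl
Reagents that add atoms: none
Why: Lithium acetylide addition to the aldehyde, in which the first equivalent is consumed by the free hydroxyl group and the second adds to the carbonyl group; the excess of the inexpensive alkyne 10 is recoverable.

Step 7
Reactants: 12 the bis-carbinol of step 6
Product: 13 3-[3,5-di-tert-butyl-4-(methoxymethoxy)phenyl]-1-[2-(3-{2-[3-(3,4-dimethoxyphenyl)prop-2-ynoyl]-5-methoxyphenoxy}propoxy)-4-methoxyphenyl]prop-2-yn-1-one (tethered bis-ynone)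
Conditions: activated MnO2 (excess), CH2Cl2, rt
Reagents that add atoms: none
Why: MnO2 oxidation is selective for alcohols that are both benzylic and propargylic, and its neutral conditions spare the acetal and the electron-rich alkynes.

Step 8
Reactants: 13 the tethered bis-ynone
Product: 15 propane-1,3-diyl-bridged 1-[3,5-di-tert-butyl-4-(methoxymethoxy)phenyl]-2,3-bis(4-methoxy-2-oxybenzoyl)-6,7-dimethoxynaphthalene (13-membered diketone macrocycle), via cyclic allene 14 (not isolated)
Conditions: hν (λ ≥ 300 nm, medium-pressure Hg lamp, Pyrex filter), degassed MeCN, 1 mM, 20 °C, stopped at full conversion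
Reagents that add atoms: none
Why: Light absorbed by either diaryl ynone gives, after intersystem crossing, a triplet that bonds through its carbonyl-bound alkyne carbon to the same carbon of the other ynone (C2–C3); this first bond closes the 13-membered ring through the O(CH2)3O bridge by end-to-end radical coupling and leaves a buta-1,3-diene-1,4-diyl biradical. The vinyl radical next to the di-tert-butylaryl group then adds to C6 of the 3,4-dimethoxyphenyl ring (C1–C8a), a six-membered closure that completes a formal [4+2] cycloaddition with the arylalkyne as the four-carbon partner, and cyclic allene 14 becomes the naphthalene by hydrogen shift from C8a to C4. The closest known reaction is the photochemical dehydro-Diels–Alder reaction of tethered bis(3-arylpropynones), which gives 1-arylnaphthalenes. No stereocentre is created, because the sp3 centre and the allene axis of 14 vanish on aromatisation. The step needs closure onto ring A alone and at its C6: both ortho carbons of the other aryl ring are flanked by tert-butyl groups, so attack there would force a tert-butyl group into the peri position beside the C1 aryl group, whereas in ring A the carbon between the alkyne and the 3-methoxy group is shielded by that methoxy group (turned toward it by the neighbouring 4-methoxy group) and C6 is open and para to a donor. The π,π* character of the alkoxy-rich ynone triplet and millimolar dilution should keep hydrogen abstraction from the OCH2 groups and intermolecular coupling in the background.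

Step 9
Reactants: 15 the bridged naphthalene of step 8
Product: 16 [1-(3,5-di-tert-butyl-4-hydroxyphenyl)-6,7-dihydroxynaphthalene-2,3-diyl]bis[(2,4-dihydroxyphenyl)methanone]
Conditions: BBr3 (20 equiv), CH2Cl2, −78 °C to rt; then H2O, 0 °C
Reagents that add atoms: none
Why: BBr3 ether cleavage (adduct formation, then bromide attack at methyl or primary carbon) removes the four methyl ethers and both O–CH2 bonds of the bridge, the latter assisted by chelation to the neighbouring ketones, while the acetal on the hindered oxygen is cleaved through its unhindered outer oxygen.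

Step 10
Reactants: 16 the di-tert-butyl heptaphenol of step 9
Product: 17 [6,7-dihydroxy-1-(4-hydroxyphenyl)naphthalene-2,3-diyl]bis[(2,4-dihydroxyphenyl)methanone] (CNP0304576.0)
Conditions: AlCl3 (12 equiv), MeNO2, toluene, 50 °C; then 1 M HCl
Reagents that add atoms: none
Why: Acid-mediated trans-tert-butylation (retro-Friedel–Crafts dealkylation), in which ipso-protonation ortho to the crowded hydroxyl group releases each tert-butyl cation to the large excess of toluene, while the acylated, aluminium-bound phenol rings are too deactivated to be re-alkylated.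

**Compound list**
1 | 2-hydroxy-4-methoxybenzaldehyde | COc1ccc(C=O)c(O)c1 | starting material
2 | 1-bromo-3-chloropropane | ClCCCBr | starting material
3 | 2-(3-chloropropoxy)-4-methoxybenzaldehyde | COc1ccc(C=O)c(OCCCCl)c1 | intermediate
4 | 3,5-di-tert-butyl-4-hydroxybenzaldehyde | CC(C)(C)c1cc(C=O)cc(C(C)(C)C)c1O | starting material
5 | 3,5-di-tert-butyl-4-(methoxymethoxy)benzaldehyde | COCOc1c(C(C)(C)C)cc(C=O)cc1C(C)(C)C | intermediate
6 | 1,3-di-tert-butyl-5-ethynyl-2-(methoxymethoxy)benzene | COCOc1c(C(C)(C)C)cc(C#C)cc1C(C)(C)C | intermediate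
7 | lithium [3,5-di-tert-butyl-4-(methoxymethoxy)phenyl]acetylide | COCOc1c(C(C)(C)C)cc(C#C[Li])cc1C(C)(C)C | intermediate (not isolated)
8 | 1-[2-(3-chloropropoxy)-4-methoxyphenyl]-3-[3,5-di-tert-butyl-4-(methoxymethoxy)phenyl]prop-2-yn-1-ol (racemic) | COCOc1c(C(C)(C)C)cc(C#CC(O)c2ccc(OC)cc2OCCCCl)cc1C(C)(C)C | intermediate
9 | 2-[3-(2-{3-[3,5-di-tert-butyl-4-(methoxymethoxy)phenyl]-1-hydroxyprop-2-yn-1-yl}-5-methoxyphenoxy)propoxy]-4-methoxybenzaldehyde (racemic) | COCOc1c(C(C)(C)C)cc(C#CC(O)c2ccc(OC)cc2OCCCOc2cc(OC)ccc2C=O)cc1C(C)(C)C | intermediate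
10 | 4-ethynyl-1,2-dimethoxybenzene | COc1ccc(C#C)cc1OC | starting material
11 | lithium (3,4-dimethoxyphenyl)acetylide | COc1ccc(C#C[Li])cc1OC | intermediate (not isolated)
12 | bis-carbinol: 3-[3,5-di-tert-butyl-4-(methoxymethoxy)phenyl]-1-[2-(3-{2-[3-(3,4-dimethoxyphenyl)-1-hydroxyprop-2-yn-1-yl]-5-methoxyphenoxy}propoxy)-4-methoxyphenyl]prop-2-yn-1-ol (diastereomer mixture) | COCOc1c(C(C)(C)C)cc(C#CC(O)c2ccc(OC)cc2OCCCOc2cc(OC)ccc2C(O)C#Cc2ccc(OC)c(OC)c2)cc1C(C)(C)C | intermediate
13 | tethered bis-ynone: 3-[3,5-di-tert-butyl-4-(methoxymethoxy)phenyl]-1-[2-(3-{2-[3-(3,4-dimethoxyphenyl)prop-2-ynoyl]-5-methoxyphenoxy}propoxy)-4-methoxyphenyl]prop-2-yn-1-one | COCOc1c(C(C)(C)C)cc(C#CC(=O)c2ccc(OC)cc2OCCCOc2cc(OC)ccc2C(=O)C#Cc2ccc(OC)c(OC)c2)cc1C(C)(C)C | intermediate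
14 | cyclic allene (1,2,4-cyclohexatriene form of ring B, sp3 CH at C8a, allene C3=C4=C4a; transient, configuration undefined) | COCOc1c(C(C)(C)C)cc(C2=C3C(=C=C4C=C(OC)C(OC)=CC42)C(=O)c2ccc(OC)cc2OCCCOc2cc(OC)ccc2C3=O)cc1C(C)(C)C | intermediate (not isolated)
15 | bridged naphthalene: 1-[3,5-di-tert-butyl-4-(methoxymethoxy)phenyl]-6,7-dimethoxynaphthalene whose C2 and C3 carry 4-methoxybenzoyl groups joined through their 2-oxygens by a propane-1,3-diyl chain (13-membered diketone ring) | COCOc1c(C(C)(C)C)cc(-c2c3c(cc4cc(OC)c(OC)cc24)C(=O)c2ccc(OC)cc2OCCCOc2cc(OC)ccc2C3=O)cc1C(C)(C)C | intermediate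
16 | [1-(3,5-di-tert-butyl-4-hydroxyphenyl)-6,7-dihydroxynaphthalene-2,3-diyl]bis[(2,4-dihydroxyphenyl)methanone] | CC(C)(C)c1cc(-c2c(C(=O)c3ccc(O)cc3O)c(C(=O)c3ccc(O)cc3O)cc3cc(O)c(O)cc23)cc(C(C)(C)C)c1O | intermediate
17 | [6,7-dihydroxy-1-(4-hydroxyphenyl)naphthalene-2,3-diyl]bis[(2,4-dihydroxyphenyl)methanone] (CNP0304576.0) | O=C(c1ccc(O)cc1O)c1cc2cc(O)c(O)cc2c(-c2ccc(O)cc2)c1C(=O)c1ccc(O)cc1O | target

**Count**
Total steps: 10. Longest linear sequence: 9 steps (4 → 5 → 6 → 8 → 9 → 12 → 13 → 15 → 16 → 17, steps 2–10).

**Steps most likely to fail, with fallbacks**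

Step 8. The excited ketone may abstract hydrogen from the neighbouring OCH2 group of the bridge and cyclise, end-to-end bonding across 13 atoms may be slow enough for intermolecular coupling to compete, or some closure may still occur at the hindered ortho carbon of ring A. The fallback gives up the photoreaction for a thermal Diels–Alder route; it sets out from 1 and comes back at 17.
- Dienophile: compound 1 is O-methylated (MeI, K2CO3, acetone) to 2,4-dimethoxybenzaldehyde F1. Two equivalents add to BrMgC≡CMgBr (from acetylene and EtMgBr, THF) to give 1,4-bis(2,4-dimethoxyphenyl)but-2-yne-1,4-diol F2, which MnO2 oxidises to 1,4-bis(2,4-dimethoxyphenyl)but-2-yne-1,4-dione F3.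
- Diene precursor: commercial 2-bromo-4,5-dimethoxybenzaldehyde is converted with HC(OMe)3 and catalytic TsOH in MeOH into 1-bromo-2-(dimethoxymethyl)-4,5-dimethoxybenzene F4. Bromine–lithium exchange (n-BuLi, THF, −78 °C) and addition to 4-methoxybenzaldehyde give [2-(dimethoxymethyl)-4,5-dimethoxyphenyl](4-methoxyphenyl)methanol F5.
- Ring construction: heating F5 with F3 and catalytic AcOH in toluene should generate 5,6-dimethoxy-1-(4-methoxyphenyl)isobenzofuran F6. F3 traps it as the oxygen-bridged cycloadduct [6,7-dimethoxy-1-(4-methoxyphenyl)-1,4-dihydro-1,4-epoxynaphthalene-2,3-diyl]bis[(2,4-dimethoxyphenyl)methanone] F7.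
- Aromatisation and deprotection: NaI/Me3SiCl in MeCN removes the bridging oxygen to give [6,7-dimethoxy-1-(4-methoxyphenyl)naphthalene-2,3-diyl]bis[(2,4-dimethoxyphenyl)methanone] F8, and BBr3 cleaves its seven methyl ethers to give 17.
- The aryl group sits on the furan carbon that becomes C1 and the dienophile is symmetrical, so no regiochemical question arises and no blocking groups are needed.

Step 10. The tert-butyl cations may be transferred to the free resorcinol or catechol rings of the substrate instead of toluene, or the aluminium phenoxides may precipitate and leave the dealkylation incomplete. The fallback moves the dealkylation to a stage where every other oxygen is still alkylated; it sets out from 15 and comes back at 17.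
- HCl in MeOH/THF removes the acetal of 15 to give the bridged 1-(3,5-di-tert-butyl-4-hydroxyphenyl) naphthalene F9.
- CF3SO3H in toluene at 50 °C, a Brønsted acid that leaves aryl ethers intact, transfers both tert-butyl groups to the solvent and gives the bridged 1-(4-hydroxyphenyl) naphthalene F10.
- BBr3 then cleaves the bridge and the four methyl ethers of F10 to give 17.
- The same detour would also answer an incomplete ether cleavage in step 9.

Step 5. The secondary propargylic alcohol may isomerise to the enone under base, or displacement of the chloride may be too slow. The fallback forms both ether bonds before any carbinol exists; it sets out from 1 and comes back at 9.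
- Two equivalents of 1 are alkylated with 1,3-dibromopropane (K2CO3, DMF) to give 2,2'-[propane-1,3-diylbis(oxy)]bis(4-methoxybenzaldehyde) F11.
- One equivalent of lithium acetylide 7 (from 6 and n-BuLi) is added at −78 °C to give 9 by statistical mono-addition.
- Unreacted F11 is recycled and the double adduct is removed by chromatography.

**Further compounds**
F1 | step 8 | 2,4-dimethoxybenzaldehyde | COc1ccc(C=O)c(OC)c1
F2 | step 8 | 1,4-bis(2,4-dimethoxyphenyl)but-2-yne-1,4-diol (diastereomer mixture) | COc1ccc(C(O)C#CC(O)c2ccc(OC)cc2OC)c(OC)c1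
F3 | step 8 | 1,4-bis(2,4-dimethoxyphenyl)but-2-yne-1,4-dione | COc1ccc(C(=O)C#CC(=O)c2ccc(OC)cc2OC)c(OC)c1
F4 | step 8 | 1-bromo-2-(dimethoxymethyl)-4,5-dimethoxybenzene | COc1cc(Br)c(C(OC)OC)cc1OC
F5 | step 8 | [2-(dimethoxymethyl)-4,5-dimethoxyphenyl](4-methoxyphenyl)methanol (racemic) | COc1ccc(C(O)c2cc(OC)c(OC)cc2C(OC)OC)cc1
F6 | step 8 | 5,6-dimethoxy-1-(4-methoxyphenyl)isobenzofuran (not isolated) | COc1ccc(-c2occ3cc(OC)c(OC)cc23)cc1
F7 | step 8 | [6,7-dimethoxy-1-(4-methoxyphenyl)-1,4-dihydro-1,4-epoxynaphthalene-2,3-diyl]bis[(2,4-dimethoxyphenyl)methanone] (racemic) | COc1ccc(cc1)C12OC(c3cc(OC)c(OC)cc31)C(C(=O)c1ccc(OC)cc1OC)=C2C(=O)c1ccc(OC)cc1OC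
F8 | step 8 | [6,7-dimethoxy-1-(4-methoxyphenyl)naphthalene-2,3-diyl]bis[(2,4-dimethoxyphenyl)methanone] | COc1ccc(-c2c(C(=O)c3ccc(OC)cc3OC)c(C(=O)c3ccc(OC)cc3OC)cc3cc(OC)c(OC)cc23)cc1
F9 | step 10 | bridged naphthalene 15 without its methoxymethyl group (1-(3,5-di-tert-butyl-4-hydroxyphenyl) compound) | CC(C)(C)c1cc(-c2c3c(cc4cc(OC)c(OC)cc24)C(=O)c2ccc(OC)cc2OCCCOc2cc(OC)ccc2C3=O)cc(C(C)(C)C)c1O
F10 | step 10 | bridged 1-(4-hydroxyphenyl)-6,7-dimethoxynaphthalene diketone macrocycle | Oc1ccc(-c2c3c(cc4cc(OC)c(OC)cc24)C(=O)c2ccc(OC)cc2OCCCOc2cc(OC)ccc2C3=O)cc1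
F11 | step 5 | 2,2'-[propane-1,3-diylbis(oxy)]bis(4-methoxybenzaldehyde) | COc1ccc(C=O)c(OCCCOc2cc(OC)ccc2C=O)c1
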